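**Plan**
1. Retrosynthesis: cut C9–C10 and C1–C11 (the CH2–CMe2 unit of cyclobutane ring D), then the C1=C9 alkene of nine-membered ring C (metathesis), then C4–C3 and C4–CH3 at the chroman ketal carbon, then C5–C6, and last lactone ring B (coumarin condensation).
2. Enabling feature: ring D is only C10 (CH2) and C11 (CMe2) bridging the C1–C9 edge of ring C, with C10 on C9 and C11 on C1. This is the imprint of a dimethylketene equivalent added across a C1=C9 alkene and then deoxygenated at C10.
3. Forward order: arene ring A is bought; ring B arises by Pechmann condensation and is turned into the 2,2-disubstituted chroman; ring C by ring-closing metathesis; ring D by keteniminium [2+2]; then C10 deoxygenation, C9 epimerisation, C8 methylenation, formylation, demethylation.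
4. Stereochemistry: C1' by ligand-controlled CuH conjugate reduction; C5 by kinetic protonation anti to the C1' phenyl; C4 by oxocarbenium capture anti to phenyl and C5 arm; C1 by face-selective cycloaddition on the locked ring C; C9 by equilibration next to the C8 ketone.
5. Numbering: ring C = C1–C9 (C4 bears O and CH3, C5 is the neighbouring ring-fusion CH, C8 bears the methylene); C10 and C11 complete ring D; C1' is the benzylic CH; a1–a6 are the arene carbons from the C1'-bearing to the O-bearing one.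

Key step: step 13

**Remarks on the chemistry**
- C8 is a stereocentre only from step 8 to step 15. Both epimers are carried together and their SMILES leave C8 open. The ketal carbon C4 in 9–15 is likewise an anomer mixture.
- The (S)-ligand in step 2 is assumed to give the 4S lactone; if the sense is the reverse, the (R)-ligand is used.
- The face of the alkene attacked in step 13 rests on a conformational argument that was not modelled here.

**Route**

Step 1
Reactants: 1 3,5-dimethoxyphenol; 2 ethyl benzoylacetate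
Product: 3 5,7-dimethoxy-4-phenylcoumarin
Conditions: CF3CO2H, 70 °C
Reagents that add atoms: none
Why: Pechmann condensation, in which acid-mediated transesterification, ring closure at the position ortho to the phenol OH and dehydration should give the coumarin without forming a stereocentre.

Step 2
Reactants: 3 5,7-dimethoxy-4-phenylcoumarin
Product: 4 (S)-5,7-dimethoxy-4-phenylchroman-2-one
Conditions: Cu(OAc)2·H2O (cat.), (S)-DTBM-SEGPHOS (cat.), (EtO)2MeSiH, t-BuOH, toluene, 0 °C → rt
Reagents that add atoms: none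
Why: Copper hydride catalysed asymmetric conjugate reduction of the β-aryl unsaturated lactone, in which the chiral bisphosphine directs hydride to one face of C1' (set as S) and t-BuOH protonates the enolate before 1,2-reduction can follow.

Step 3
Reactants: 4 (S)-5,7-dimethoxy-4-phenylchroman-2-one
Product: 6 (3R,4S)-3-allyl-5,7-dimethoxy-4-phenylchroman-2-one (trans), via lithium enolate 5 (not isolated)
Conditions: LiN(SiMe3)2, THF, −78 °C; allyl bromide, −78 °C
Reagents that add atoms: allyl bromide, C=CCBr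
Why: Lactone enolate alkylation with a reactive allylic halide, where the peri methoxy group holds the C1' phenyl pseudo-axial so that the electrophile enters anti to it and C5 is first formed trans (corrected in step 4).

Step 4
Reactants: 6 (3R,4S)-3-allyl-5,7-dimethoxy-4-phenylchroman-2-one
Product: 8 (3S,4S)-3-allyl-5,7-dimethoxy-4-phenylchroman-2-one (cis), via lithium enolate 7 (not isolated)
Conditions: LiN(i-Pr)2, THF, −78 → −40 °C; 2,6-di-tert-butyl-4-methylphenol, THF, −78 °C; H2O
Reagents that add atoms: none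
Why: Kinetic protonation of the planar enolate, in which the proton is delivered anti to the pseudo-axial phenyl just as the allyl group was, so that C5 is inverted and the allyl arm ends up cis to phenyl (5S).

Step 5
Reactants: 8 (3S,4S)-3-allyl-5,7-dimethoxy-4-phenylchroman-2-one
Product: 10 (3S,4S)-3-allyl-2,5,7-trimethoxy-2-methyl-4-phenylchroman (anomer mixture), via methyl lactol 9 (not isolated)
Conditions: MeLi, THF, −78 °C; AcOH, −78 °C; then PPTS, MeOH, 3 Å MS, rt
Reagents that add atoms: methyllithium, [Li]C; methanol, CO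
Why: Mono-addition of methyllithium to the aryl lactone followed by acid-catalysed lactol-to-ketal exchange in methanol should give the mixed methyl ketal, and any enol ether formed on the way re-protonates anti to the phenyl so that C5 is kept.

Step 6
Reactants: 10 (3S,4S)-3-allyl-2,5,7-trimethoxy-2-methyl-4-phenylchroman
Product: 12 3-[(3S,4S)-2,5,7-trimethoxy-2-methyl-4-phenylchroman-3-yl]propan-1-ol, via B-alkyl-9-BBN adduct 11 (not isolated)
Conditions: 9-BBN, THF, 0 °C → rt; NaOH, H2O2, 0 °C
Reagents that add atoms: hydrogen peroxide, OO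
Why: Anti-Markovnikov hydroboration–oxidation of the only alkene, with the ketal stable to the borane and to alkaline peroxide.

Step 7
Reactants: 12 3-[(3S,4S)-2,5,7-trimethoxy-2-methyl-4-phenylchroman-3-yl]propan-1-ol
Product: 13 3-[(3S,4S)-2,5,7-trimethoxy-2-methyl-4-phenylchroman-3-yl]propanal
Conditions: Dess–Martin periodinane, pyridine, CH2Cl2, 0 °C → rt
Reagents that add atoms: none
Why: Dess–Martin oxidation under buffered conditions stops at the aldehyde and spares the acid-labile ketal.

Step 8
Reactants: 13 3-[(3S,4S)-2,5,7-trimethoxy-2-methyl-4-phenylchroman-3-yl]propanal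
Product: 14 5-[(3S,4S)-2,5,7-trimethoxy-2-methyl-4-phenylchroman-3-yl]pent-1-en-3-ol (C8 epimers)
Conditions: CH2=CHMgBr, THF, −78 °C; H2O
Reagents that add atoms: vinylmagnesium bromide, C=C[Mg]Br
Why: Grignard addition to the unhindered aldehyde, where C8 is formed without control, which is acceptable because C8 becomes sp2 again in step 16.

Step 9
Reactants: 14 5-[(3S,4S)-2,5,7-trimethoxy-2-methyl-4-phenylchroman-3-yl]pent-1-en-3-ol
Product: 15 5-[(3S,4S)-2,5,7-trimethoxy-2-methyl-4-phenylchroman-3-yl]pent-1-en-3-yl pivalate (C8 epimers)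
Conditions: t-BuCOCl, DMAP (cat.), pyridine, CH2Cl2, 0 °C → rt
Reagents that add atoms: pivaloyl chloride, CC(C)(C)C(=O)Cl
Why: DMAP-catalysed acylation of the secondary allylic alcohol gives a bulky ester that survives the organozinc and Lewis acid steps and later polarises the C1=C9 alkene.

Step 10
Reactants: 15 5-[(3S,4S)-2,5,7-trimethoxy-2-methyl-4-phenylchroman-3-yl]pent-1-en-3-yl pivalate
Product: 17 5-[(2R,3S,4S)-2-(but-3-en-1-yl)-5,7-dimethoxy-2-methyl-4-phenylchroman-3-yl]pent-1-en-3-yl pivalate (C8 epimers), via chromenylium triflate 16 (not isolated)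
Conditions: Zn(CH2CH2CH=CH2)2 [from CH2=CHCH2CH2MgBr, ZnCl2, Et2O], TMSOTf, CH2Cl2, −78 → −30 °C
Reagents that add atoms: di(but-3-enyl)zinc, C=CCC[Zn]CCC=C (made in the flask from but-3-enylmagnesium bromide, C=CCC[Mg]Br, and ZnCl2)
Why: Lewis acid ionisation of the ketal to the 2-methylchromenylium ion and its alkylation by a dialkylzinc (oxocarbenium alkylation as in C-glycoside synthesis), where the nucleophile adds anti to both the C5 arm and the C1' phenyl so that the butenyl chain is trans to the arm and the methyl cis to it (4R).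

Step 11
Reactants: 17 5-[(2R,3S,4S)-2-(but-3-en-1-yl)-5,7-dimethoxy-2-methyl-4-phenylchroman-3-yl]pent-1-en-3-yl pivalate
Product: 18 5-[(2R,3S,4S)-6,8-dibromo-2-(but-3-en-1-yl)-5,7-dimethoxy-2-methyl-4-phenylchroman-3-yl]pent-1-en-3-yl pivalate (C8 epimers)
Conditions: NBS, MeCN, −20 → 0 °C, dark
Reagents that add atoms: N-bromosuccinimide, O=C1CCC(=O)N1Br
Why: Electrophilic aromatic bromination of the phloroglucinol triether at a3 and a5 should be far faster than attack on the monosubstituted alkenes, and the bromines block the arene and later carry the formyl groups.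

Step 12
Reactants: 18 5-[(2R,3S,4S)-6,8-dibromo-2-(but-3-en-1-yl)-5,7-dimethoxy-2-methyl-4-phenylchroman-3-yl]pent-1-en-3-yl pivalate
Product: 19 chroman-fused (Z)-cyclononenyl pivalate (1'S,4R,5S; C1=C9 alkene; C8 pivalate as both epimers; bromines at a3 and a5)
Conditions: second-generation Grubbs catalyst RuCl2(=CHPh)(PCy3)(H2IMes) (cat.), toluene (high dilution), 80 °C
Reagents that add atoms: none
Why: Ring-closing metathesis that initiates at the unhindered butenyl alkene and closes onto the vinyl group of the allylic pivalate to form C1=C9, with the trans-disposed C3 and C6 chains on ring B held close and the nine-membered ring enforcing the Z alkene.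

Step 13
Reactants: 19 chroman-fused (Z)-cyclononenyl pivalate; 20 1-chloro-N,N,2-trimethylprop-1-en-1-amine
Product: 23 cis-fused 11,11-dimethylcyclobutan-10-one on the C1–C9 bond (1R,9R; C8 pivalate retained), via tetramethylketeniminium trichlorozincate 21 (not isolated), via cyclobutaniminium salt 22 (not isolated)
Conditions: ZnCl2, CH2Cl2, rt → 40 °C; then H2O, rt
Reagents that add atoms: water, O
Why: ZnCl2 abstracts chloride from 20 to give keteniminium ion 21, whose electrophilic sp carbon (future C10) bonds to C9 while positive charge builds at C1, and the enamine carbon (future C11) then bonds to C1 on the same face; this polar, near-concerted suprafacial [2+2] is the known keteniminium–olefin cycloaddition that gives 2,2-dimethylcyclobutanones from unactivated alkenes, and water hydrolyses iminium 22 to the ketone. Ring D thus closes by collapse of the 1,4-dipole, C11 onto the C1 cation, after the intermolecular C9–C10 bond has formed. C1 and C9 are set together: the Z geometry and the suprafacial addition make the ring fusion cis, and the reagent is expected to approach the exposed outer face of the alkene in ring C, which is locked by the trans-fused ring B; that face must be the one anti to H5, which gives 1R. The regioselectivity needed (C10 on C9) is secured by the C8 pivalate, which inductively disfavours charge at C9 and keeps the bulky CMe2 terminus at the remote C1. The chemoselectivity needed is secured by the two bromines, which leave the electron-rich arene no position for acylation. The C9 configuration of the cis adduct is corrected in step 17.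

Step 14
Reactants: 23 cis-fused 11,11-dimethylcyclobutan-10-one
Product: 25 cis-fused 11,11-dimethylcyclobutane with C10 as CH2 (1R,9R; C8 pivalate), via tosylhydrazone 24 (not isolated)
Conditions: TsNHNH2, EtOH, 60 °C; then catecholborane, CHCl3, 0 °C; NaOAc·3H2O, 60 °C
Reagents that add atoms: none
Why: Tosylhydrazone reduction with catecholborane, a mild Wolff–Kishner-type deoxygenation in which hydride adds to the strained C=N and acetate-induced loss of sulfinate and N2 leaves C10 as CH2, under near-neutral conditions that avoid the β-elimination or retro-aldol opening hot alkali would cause in a β-acyloxy cyclobutanone and that spare the aryl bromides.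

Step 15
Reactants: 25 cis-fused cyclobutane pivalate
Product: 26 cis-fused C8 alcohol (1R,9R; C8 epimers)
Conditions: i-Bu2AlH, CH2Cl2, −78 → 0 °C; aq. Rochelle salt
Reagents that add atoms: none
Why: Reductive cleavage of the hindered pivalate by an aluminium hydride that does not touch aryl bromides.

Step 16
Reactants: 26 cis-fused C8 alcohol
Product: 27 cis-fused C8 ketone (1R,9R)
Conditions: Dess–Martin periodinane, pyridine, CH2Cl2, rt
Reagents that add atoms: none
Why: Dess–Martin oxidation of the secondary alcohol merges both C8 epimers into one ketone.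

Step 17
Reactants: 27 cis-fused C8 ketone
Product: 28 trans-fused C8 ketone (1R,9S)
Conditions: KOt-Bu (cat.), t-BuOH/THF, rt
Reagents that add atoms: none
Why: Base-mediated epimerisation through the C8 enolate, in which C9, now α to the ketone, should equilibrate from the cis to the trans ring fusion that is expected to be the more stable one in bicyclo[7.2.0]undecanones of this type.

Step 18
Reactants: 28 trans-fused C8 ketone
Product: 29 dibromo di-O-methyl ether with the exocyclic C8 methylene (1R,9S,1'S,4R,5S)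
Conditions: Ph3PCH3Br, KOt-Bu, THF, 0 → 50 °C
Reagents that add atoms: methyltriphenylphosphonium bromide, [Br-].C[P+](c1ccccc1)(c1ccccc1)c1ccccc1
Why: Wittig methylenation of the ring ketone installs the exocyclic alkene, and any enolisation under the basic conditions only returns the thermodynamic trans fusion.

Step 19
Reactants: 29 dibromo di-O-methyl ether
Product: 31 di-O-methyl ether of the target (formyl groups at a3 and a5), via dilithioarene 30 (not isolated)
Conditions: t-BuLi, THF, −78 °C; DMF, −78 → 0 °C; 1 M aq. HCl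
Reagents that add atoms: N,N-dimethylformamide, CN(C)C=O
Why: Double bromine–lithium exchange, each aryllithium being flanked by two oxygen substituents, followed by formylation with DMF converts both bromides into aldehydes.

Step 20
Reactants: 31 di-O-methyl ether of the target
Product: 32 CNP0253700.3 (target)
Conditions: MgI2·OEt2, toluene, 80 °C; 1 M aq. HCl
Reagents that add atoms: none
Why: Chelation-assisted demethylation, in which magnesium bound between a formyl oxygen and the neighbouring methoxy group activates the methyl for attack by iodide, should cleave both aryl methyl ethers and spare the tertiary chroman ether and the exocyclic alkene.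

**Compound list**
1 | 3,5-dimethoxyphenol | COc1cc(O)cc(OC)c1 | starting material
2 | ethyl benzoylacetate | CCOC(=O)CC(=O)c1ccccc1 | starting material
3 | 5,7-dimethoxy-4-phenylcoumarin | O=c1cc(-c2ccccc2)c2c(OC)cc(OC)cc2o1 | intermediate
4 | (S)-5,7-dimethoxy-4-phenylchroman-2-one | O=C1C[C@@H](c2ccccc2)c2c(OC)cc(OC)cc2O1 | intermediate
5 | lithium enolate of 4 | [Li+].[O-]C1=C[C@@H](c2ccccc2)c2c(OC)cc(OC)cc2O1 | intermediate
6 | (3R,4S)-3-allyl-5,7-dimethoxy-4-phenylchroman-2-one (trans) | C=CC[C@@H]1[C@@H](c2ccccc2)c2c(OC)cc(OC)cc2OC1=O | intermediate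
7 | lithium enolate of 6 | [Li+].[O-]C1=C(CC=C)[C@@H](c2ccccc2)c2c(OC)cc(OC)cc2O1 | intermediate
8 | (3S,4S)-3-allyl-5,7-dimethoxy-4-phenylchroman-2-one (cis) | C=CC[C@H]1[C@@H](c2ccccc2)c2c(OC)cc(OC)cc2OC1=O | intermediate
9 | (3S,4S)-3-allyl-5,7-dimethoxy-2-methyl-4-phenylchroman-2-ol (methyl lactol, anomers, in equilibrium with the open keto-phenol) | C=CC[C@H]1[C@@H](c2ccccc2)c2c(OC)cc(OC)cc2OC1(C)O | intermediate
10 | (3S,4S)-3-allyl-2,5,7-trimethoxy-2-methyl-4-phenylchroman (anomers) | C=CC[C@H]1[C@@H](c2ccccc2)c2c(OC)cc(OC)cc2OC1(C)OC | intermediate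
11 | B-alkyl-9-BBN adduct of 10 | C1CC2CCCC(C1)B2CCC[C@H]1[C@@H](c2ccccc2)c2c(OC)cc(OC)cc2OC1(C)OC | intermediate
12 | 3-[(3S,4S)-2,5,7-trimethoxy-2-methyl-4-phenylchroman-3-yl]propan-1-ol | OCCC[C@H]1[C@@H](c2ccccc2)c2c(OC)cc(OC)cc2OC1(C)OC | intermediate
13 | 3-[(3S,4S)-2,5,7-trimethoxy-2-methyl-4-phenylchroman-3-yl]propanal | O=CCC[C@H]1[C@@H](c2ccccc2)c2c(OC)cc(OC)cc2OC1(C)OC | intermediate
14 | 5-[(3S,4S)-2,5,7-trimethoxy-2-methyl-4-phenylchroman-3-yl]pent-1-en-3-ol (C8 epimers) | C=CC(O)CC[C@H]1[C@@H](c2ccccc2)c2c(OC)cc(OC)cc2OC1(C)OC | intermediate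
15 | pivalate of 14 (C8 epimers) | C=CC(OC(=O)C(C)(C)C)CC[C@H]1[C@@H](c2ccccc2)c2c(OC)cc(OC)cc2OC1(C)OC | intermediate
16 | 2-methylchromenylium (oxocarbenium) triflate from 15 | C=CC(OC(=O)C(C)(C)C)CC[C@H]1[C@@H](c2ccccc2)c2c(OC)cc(OC)cc2[O+]=C1C.[O-]S(=O)(=O)C(F)(F)F | intermediate
17 | 5-[(2R,3S,4S)-2-(but-3-en-1-yl)-5,7-dimethoxy-2-methyl-4-phenylchroman-3-yl]pent-1-en-3-yl pivalate (C8 epimers) | C=CC(OC(=O)C(C)(C)C)CC[C@H]1[C@@H](c2ccccc2)c2c(OC)cc(OC)cc2O[C@]1(C)CCC=C | intermediate
18 | 6,8-dibromo derivative of 17 (C8 epimers) | C=CC(OC(=O)C(C)(C)C)CC[C@H]1[C@@H](c2ccccc2)c2c(OC)c(Br)c(OC)c(Br)c2O[C@]1(C)CCC=C | intermediate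
19 | chroman-fused (Z)-cyclononenyl pivalate (1'S,4R,5S; C8 epimers) | CC(C)(C)C(=O)OC1CC[C@H]2[C@@H](c3ccccc3)c3c(OC)c(Br)c(OC)c(Br)c3O[C@]2(C)CC/C=C\1 | intermediate
20 | 1-chloro-N,N,2-trimethylprop-1-en-1-amine | CC(C)=C(Cl)N(C)C | starting material
21 | tetramethylketeniminium trichlorozincate | CC(C)=C=[N+](C)C.Cl[Zn-](Cl)Cl | intermediate
22 | cis-fused cyclobutaniminium trichlorozincate | CC(C)(C)C(=O)OC1CC[C@H]2[C@@H](c3ccccc3)c3c(OC)c(Br)c(OC)c(Br)c3O[C@]2(C)CC[C@@H]2[C@H]1C(=[N+](C)C)C2(C)C.Cl[Zn-](Cl)Cl | intermediate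
23 | cis-fused 11,11-dimethylcyclobutan-10-one (1R,9R; C8 pivalate) | CC(C)(C)C(=O)OC1CC[C@H]2[C@@H](c3ccccc3)c3c(OC)c(Br)c(OC)c(Br)c3O[C@]2(C)CC[C@@H]2[C@H]1C(=O)C2(C)C | intermediate
24 | tosylhydrazone of 23 | CC(C)(C)C(=O)OC1CC[C@H]2[C@@H](c3ccccc3)c3c(OC)c(Br)c(OC)c(Br)c3O[C@]2(C)CC[C@@H]2[C@H]1C(=NNS(=O)(=O)c1ccc(C)cc1)C2(C)C | intermediate
25 | cis-fused gem-dimethylcyclobutane, C10 = CH2 (1R,9R; C8 pivalate) | CC(C)(C)C(=O)OC1CC[C@H]2[C@@H](c3ccccc3)c3c(OC)c(Br)c(OC)c(Br)c3O[C@]2(C)CC[C@@H]2[C@H]1CC2(C)C | intermediate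
26 | cis-fused C8 alcohol (1R,9R; C8 epimers) | OC1CC[C@H]2[C@@H](c3ccccc3)c3c(OC)c(Br)c(OC)c(Br)c3O[C@]2(C)CC[C@@H]2[C@H]1CC2(C)C | intermediate
27 | cis-fused C8 ketone (1R,9R) | O=C1CC[C@H]2[C@@H](c3ccccc3)c3c(OC)c(Br)c(OC)c(Br)c3O[C@]2(C)CC[C@@H]2[C@H]1CC2(C)C | intermediate
28 | trans-fused C8 ketone (1R,9S) | O=C1CC[C@H]2[C@@H](c3ccccc3)c3c(OC)c(Br)c(OC)c(Br)c3O[C@]2(C)CC[C@@H]2[C@@H]1CC2(C)C | intermediate
29 | dibromo di-O-methyl ether with C8 methylene | C=C1CC[C@H]2[C@@H](c3ccccc3)c3c(OC)c(Br)c(OC)c(Br)c3O[C@]2(C)CC[C@@H]2[C@@H]1CC2(C)C | intermediate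
30 | a3,a5-dilithioarene from 29 | C=C1CC[C@H]2[C@@H](c3ccccc3)c3c(OC)c([Li])c(OC)c([Li])c3O[C@]2(C)CC[C@@H]2[C@@H]1CC2(C)C | intermediate
31 | di-O-methyl ether of the target | C=C1CC[C@H]2[C@@H](c3ccccc3)c3c(OC)c(C=O)c(OC)c(C=O)c3O[C@]2(C)CC[C@@H]2[C@@H]1CC2(C)C | intermediate
32 | CNP0253700.3 | C=C1CC[C@H]2[C@@H](c3ccccc3)c3c(O)c(C=O)c(O)c(C=O)c3O[C@]2(C)CC[C@@H]2[C@@H]1CC2(C)C | target

**Totals**
Total step count: 20. Longest linear sequence: 20 steps (1 and 2 to 32; 20 enters at step 13).

**Steps most likely to fail**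

Step 10. The dialkylzinc may be too slow for the tertiary oxocarbenium ion, so that proton loss to the enol ether or capture from the wrong face competes. The fallback sets out from 12 and returns at 17; it introduces the C4 chain with an allylsilane and lengthens it by one carbon. Alcohol 12 is silylated (t-BuPh2SiCl, imidazole) to the silyl ether F1. Hosomi–Sakurai allylation (allyltrimethylsilane, TMSOTf, CH2Cl2, −78 °C) then gives the 2-allylchroman F2 with the same facial preference. Hydroboration–oxidation (9-BBN; NaOH, H2O2) gives the primary alcohol F3, Dess–Martin oxidation the aldehyde F4, and Wittig methylenation (Ph3PCH3Br, KOt-Bu) the butenyl chroman F5. Fluoride (Bu4NF) frees the arm alcohol F6, Dess–Martin oxidation gives the arm aldehyde F7, vinylmagnesium bromide the allylic alcohol F8, and pivaloylation leads back to 17.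

Step 12. Closure of the strained nine-membered ring needs the chroman conformer with C3 and C6 both equatorial, in which the C4 methyl and the C1' phenyl are syn-axial; if that conformer is scarce, intermolecular metathesis takes over. The fallback sets out from 12 and returns at 19; it closes ring C at C8–C9 by an intramolecular Nozaki–Hiyama–Kishi reaction. Alcohol 12 is pivaloylated to the primary pivalate F9 and butenylated as in step 10 to the butenyl chroman F10. Lemieux–Johnson cleavage (OsO4 cat., NaIO4, 2,6-lutidine) gives the chain aldehyde F11, and Stork–Zhao olefination (Ph3PCH2I iodide, NaN(SiMe3)2, THF, −78 °C) the (Z)-vinyl iodide F12. i-Bu2AlH removes the pivalate to give the iodo alcohol F13, and Dess–Martin oxidation gives the iodo aldehyde F14. CrCl2 with catalytic NiCl2 in DMSO at high dilution closes the ring to the (Z)-cyclononenol F15, pivaloylation gives the bromine-free cyclononenyl pivalate F16, and NBS dibromination leads back to 19.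

Step 13. The hindered Z alkene may react slowly with the bulky keteniminium ion, which leaves time for ZnCl2 to ionise the allylic pivalate, and attack on the undesired alkene face cannot be excluded. The fallback sets out from 19 and returns at 23; it uses a smaller, more electrophilic ketene and adds the methyl groups afterwards. Dichloroketene (Cl3CCOCl, Zn(Cu), Et2O) is added across C1=C9 with the same polarity to give the dichlorocyclobutanone F17. Its two chlorines are exchanged for methyl groups with excess Me2CuLi followed by MeI (reductive gem-dimethylation of an α,α-dihaloketone through the C11 enolate, which never places negative charge at C9), leading back to 23. The C8 epimers of 19 can be separated beforehand so that each is tested on its own.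

**Further compounds**
F1 | step 10 | (3S,4S)-3-[3-(tert-butyldiphenylsilyloxy)propyl]-2,5,7-trimethoxy-2-methyl-4-phenylchroman (anomers) | CC(C)(C)[Si](OCCC[C@H]1[C@@H](c2ccccc2)c2c(OC)cc(OC)cc2OC1(C)OC)(c1ccccc1)c1ccccc1
F2 | step 10 | (2R,3S,4S)-2-allyl-3-[3-(tert-butyldiphenylsilyloxy)propyl]-5,7-dimethoxy-2-methyl-4-phenylchroman | CC(C)(C)[Si](OCCC[C@H]1[C@@H](c2ccccc2)c2c(OC)cc(OC)cc2O[C@]1(C)CC=C)(c1ccccc1)c1ccccc1
F3 | step 10 | 3-[(2R,3S,4S)-3-[3-(tert-butyldiphenylsilyloxy)propyl]-5,7-dimethoxy-2-methyl-4-phenylchroman-2-yl]propan-1-ol | CC(C)(C)[Si](OCCC[C@H]1[C@@H](c2ccccc2)c2c(OC)cc(OC)cc2O[C@]1(C)CCCO)(c1ccccc1)c1ccccc1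
F4 | step 10 | 3-[(2R,3S,4S)-3-[3-(tert-butyldiphenylsilyloxy)propyl]-5,7-dimethoxy-2-methyl-4-phenylchroman-2-yl]propanal | CC(C)(C)[Si](OCCC[C@H]1[C@@H](c2ccccc2)c2c(OC)cc(OC)cc2O[C@]1(C)CCC=O)(c1ccccc1)c1ccccc1
F5 | step 10 | (2R,3S,4S)-2-(but-3-en-1-yl)-3-[3-(tert-butyldiphenylsilyloxy)propyl]-5,7-dimethoxy-2-methyl-4-phenylchroman | CC(C)(C)[Si](OCCC[C@H]1[C@@H](c2ccccc2)c2c(OC)cc(OC)cc2O[C@]1(C)CCC=C)(c1ccccc1)c1ccccc1
F6 | step 10 | 3-[(2R,3S,4S)-2-(but-3-en-1-yl)-5,7-dimethoxy-2-methyl-4-phenylchroman-3-yl]propan-1-ol | OCCC[C@H]1[C@@H](c2ccccc2)c2c(OC)cc(OC)cc2O[C@]1(C)CCC=C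
F7 | step 10 | 3-[(2R,3S,4S)-2-(but-3-en-1-yl)-5,7-dimethoxy-2-methyl-4-phenylchroman-3-yl]propanal | O=CCC[C@H]1[C@@H](c2ccccc2)c2c(OC)cc(OC)cc2O[C@]1(C)CCC=C
F8 | step 10 | 5-[(2R,3S,4S)-2-(but-3-en-1-yl)-5,7-dimethoxy-2-methyl-4-phenylchroman-3-yl]pent-1-en-3-ol (C8 epimers) | C=CC(O)CC[C@H]1[C@@H](c2ccccc2)c2c(OC)cc(OC)cc2O[C@]1(C)CCC=C
F9 | step 12 | 3-[(3S,4S)-2,5,7-trimethoxy-2-methyl-4-phenylchroman-3-yl]propyl pivalate (anomers) | CC(C)(C)C(=O)OCCC[C@H]1[C@@H](c2ccccc2)c2c(OC)cc(OC)cc2OC1(C)OC
F10 | step 12 | 3-[(2R,3S,4S)-2-(but-3-en-1-yl)-5,7-dimethoxy-2-methyl-4-phenylchroman-3-yl]propyl pivalate | CC(C)(C)C(=O)OCCC[C@H]1[C@@H](c2ccccc2)c2c(OC)cc(OC)cc2O[C@]1(C)CCC=C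
F11 | step 12 | 3-[(2R,3S,4S)-5,7-dimethoxy-2-methyl-2-(3-oxopropyl)-4-phenylchroman-3-yl]propyl pivalate | CC(C)(C)C(=O)OCCC[C@H]1[C@@H](c2ccccc2)c2c(OC)cc(OC)cc2O[C@]1(C)CCC=O
F12 | step 12 | 3-[(2R,3S,4S)-2-[(Z)-4-iodobut-3-en-1-yl]-5,7-dimethoxy-2-methyl-4-phenylchroman-3-yl]propyl pivalate | CC(C)(C)C(=O)OCCC[C@H]1[C@@H](c2ccccc2)c2c(OC)cc(OC)cc2O[C@]1(C)CC/C=C\I
F13 | step 12 | 3-[(2R,3S,4S)-2-[(Z)-4-iodobut-3-en-1-yl]-5,7-dimethoxy-2-methyl-4-phenylchroman-3-yl]propan-1-ol | OCCC[C@H]1[C@@H](c2ccccc2)c2c(OC)cc(OC)cc2O[C@]1(C)CC/C=C\I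
F14 | step 12 | 3-[(2R,3S,4S)-2-[(Z)-4-iodobut-3-en-1-yl]-5,7-dimethoxy-2-methyl-4-phenylchroman-3-yl]propanal | O=CCC[C@H]1[C@@H](c2ccccc2)c2c(OC)cc(OC)cc2O[C@]1(C)CC/C=C\I
F15 | step 12 | bromine-free chroman-fused (Z)-cyclononen-8-ol (1'S,4R,5S; C8 epimers) | OC1CC[C@H]2[C@@H](c3ccccc3)c3c(OC)cc(OC)cc3O[C@]2(C)CC/C=C\1
F16 | step 12 | bromine-free chroman-fused (Z)-cyclononenyl pivalate (C8 epimers) | CC(C)(C)C(=O)OC1CC[C@H]2[C@@H](c3ccccc3)c3c(OC)cc(OC)cc3O[C@]2(C)CC/C=C\1
F17 | step 13 | cis-fused 11,11-dichlorocyclobutan-10-one on the C1–C9 bond (C8 pivalate) | CC(C)(C)C(=O)OC1CC[C@H]2[C@@H](c3ccccc3)c3c(OC)c(Br)c(OC)c(Br)c3O[C@]2(C)CC[C@@H]2[C@H]1C(=O)C2(Cl)Cl
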